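**Plan**
- The methylene bridge is cut on both sides (C7–CH2 and CH2–C3 of the pyranone). This gives dihydrobenzofuran 12, a one-carbon iminium reagent and 6-ethyl-4-hydroxy-5-methyl-2-pyranone 16 (from pentan-3-one and malonyl dichloride).
- In 12 (O1, C2, C3, C3a, C4 to C7, C7a) the carbons C4, C5, C6 and the exocyclic acyl carbon are a 1,3,5-tricarbonyl array, whereas O1, C2, C3, C3a and C7a make up a 4,5-dihydrofuran that needs no benzene ring. The C4–C5 bond is therefore cut, leading to diketo ester 10.
- 10 is cut at C5–acyl and at C6–C7 back to the 2-methyl-dihydrofuran ester 6, and 6 at O1–C2 and C3–C3a to methyl acetoacetate and oxidised prenyl acetate.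
- Forward order: dihydrofuran ring (step 4), chain growth by two enolate acylations (steps 5 and 7), benzene ring (step 8), pyranone made separately (step 10), union through a Mannich base (steps 11 and 12).
- C2 is set by the chiral diphosphine in the palladium-catalysed ring closure of step 4. The acyl stereocentre is bought as (R)-2-methylbutanoic acid and is never enolised.

Key step: step 8

Assumption: the (R,R)-configured ligand is taken to give the (R)-ether in step 4 (otherwise its enantiomer is used); 4 and 5 are racemic at their enolisable C2, which becomes sp2 in step 4.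

**Route**

Step 1
Reactants: 1 3-methylbut-2-en-1-yl acetate (prenyl acetate)
Product: 2 (E)-4-hydroxy-3-methylbut-2-en-1-yl acetate
Conditions: SeO2 (0.3 equiv), t-BuOOH (70% aq., 2.5 equiv), salicylic acid (0.1 equiv), CH2Cl2, rt
Reagents that add atoms: tert-butyl hydroperoxide, CC(C)(C)OO (oxygen, passed on by SeO2)
Why: Allylic oxidation with SeO2 (ene reaction, then [2,3]-sigmatropic shift) hydroxylates the (E)-methyl group of a trisubstituted alkene selectively and leaves the allylic acetate alone.

Step 2
Reactants: 3 methyl acetoacetate; 2 (E)-4-hydroxy-3-methylbut-2-en-1-yl acetate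
Product: 4 methyl (E)-2-acetyl-6-hydroxy-5-methylhex-4-enoate
Conditions: 3 (2 equiv), NaH (1.8 equiv), THF, 0 °C; then 2, Pd(PPh3)4 (3 mol %), 50 °C
Reagents that add atoms: none
Why: Tsuji–Trost allylation, in which zerovalent palladium ionises only the allylic acetate (the free alcohol is no leaving group) and the soft sodium enolate, used in excess against double allylation, attacks the unsubstituted CH2 terminus of the allyl complex to give the linear (E)-product.

Step 3
Reactants: 4 methyl (E)-2-acetyl-6-hydroxy-5-methylhex-4-enoate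
Product: 5 methyl (E)-2-acetyl-6-[(methoxycarbonyl)oxy]-5-methylhex-4-enoate
Conditions: ClCO2Me (1.2 equiv), pyridine, CH2Cl2, 0 °C
Reagents that add atoms: methyl chloroformate, COC(=O)Cl
Why: Acylation of the primary allylic alcohol by the chloroformate is much faster than O-acylation of the keto ester enol and installs a leaving group that ionises under neutral conditions.

Step 4
Reactants: 5 methyl (E)-2-acetyl-6-[(methoxycarbonyl)oxy]-5-methylhex-4-enoate
Product: 6 methyl (R)-2-methyl-5-(prop-1-en-2-yl)-4,5-dihydrofuran-3-carboxylate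
Conditions: Pd2(dba)3·CHCl3 (2.5 mol %), (R,R)-DACH-phenyl ligand N,N'-[(1R,2R)-cyclohexane-1,2-diyl]bis[2-(diphenylphosphanyl)benzamide] (7.5 mol %), CH2Cl2, rt
Reagents that add atoms: none
Why: Intramolecular asymmetric Tsuji–Trost O-allylation, in which the carbonate ionises to a 2-methylallyl palladium complex and methoxide (after loss of CO2), the keto ester enolate closes the five-membered ring through oxygen at the near allyl terminus (5-exo; the seven-membered ether is slower and a C-alkylated vinylcyclopropane would reopen), and the new stereocentre (C5 of the dihydrofuran, later C2 of the benzofuran) is set by the chiral pocket of the diphosphine, which selects between the two allyl faces that interconvert by π–σ–π exchange at the CH2 terminus.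

Step 5
Reactants: 6 methyl (R)-2-methyl-5-(prop-1-en-2-yl)-4,5-dihydrofuran-3-carboxylate
Product: 7 methyl (R)-2-(2-oxopropyl)-5-(prop-1-en-2-yl)-4,5-dihydrofuran-3-carboxylate
Conditions: LiN(iPr)2 (1.1 equiv), THF, −78 °C; then MeC(O)N(OMe)Me (1.2 equiv), −78 → −20 °C; aq. NH4Cl
Reagents that add atoms: N-methoxy-N-methylacetamide, CC(=O)N(C)OC
Why: Vinylogous Claisen acylation, in which the base removes a proton from the 2-methyl group (the only γ-position of the β-alkoxy acrylate), the dienolate reacts at that carbon as 6-methyl-1,3-dioxin-4-ones do, and the chelated tetrahedral adduct of the N-methoxy-N-methyl amide lasts until quench, preventing over-addition and proton loss from the more acidic product.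

Step 6
Reactants: 8 (R)-2-methylbutanoic acid
Product: 9 (R)-N-methoxy-N,2-dimethylbutanamide
Conditions: 1,1'-carbonyldiimidazole (1.1 equiv), CH2Cl2, rt; then MeNHOMe·HCl (1.2 equiv), rt
Reagents that add atoms: N,O-dimethylhydroxylamine hydrochloride, CNOC.Cl
Why: Amide formation through the acyl imidazolide needs no strong base, so the α-stereocentre should not be enolised.

Step 7
Reactants: 7 methyl (R)-2-(2-oxopropyl)-5-(prop-1-en-2-yl)-4,5-dihydrofuran-3-carboxylate; 9 (R)-N-methoxy-N,2-dimethylbutanamide
Product: 10 methyl (R)-2-[(R)-5-methyl-2,4-dioxoheptyl]-5-(prop-1-en-2-yl)-4,5-dihydrofuran-3-carboxylate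
Conditions: LiN(iPr)2 (2.2 equiv), THF, −78 → −40 °C; then 9 (1.1 equiv), −78 → 0 °C; aq. NH4Cl
Reagents that add atoms: none
Why: Dianion acylation as with β-keto esters and keto-dioxinones, in which the first equivalent of base deprotonates the CH2 between ring and ketone (this also turns the ester into part of an enolate and so protects it), the second gives the terminal methyl carbanion, and this more basic carbon adds to the amide, whose stable tetrahedral adduct stops at the ketone and whose own α-proton is too weakly acidic to be removed.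

Step 8
Reactants: 10 methyl (R)-2-[(R)-5-methyl-2,4-dioxoheptyl]-5-(prop-1-en-2-yl)-4,5-dihydrofuran-3-carboxylate
Product: 12 (R)-1-[(R)-4,6-dihydroxy-2-(prop-1-en-2-yl)-2,3-dihydrobenzofuran-5-yl]-2-methylbutan-1-one, via cyclic triketone 11 (not isolated)
Conditions: Mg(OMe)2 (4 equiv), MeOH, reflux; then cold 1 M HCl to pH 3
Reagents that add atoms: none
Why: Mg(OMe)2 turns the 1,3-diketone into its chelated magnesium enolate, whose central carbon (future C5) adds to the ester carbonyl on the dihydrofuran (future C4); loss of methoxide gives triketone 11, which enolises twice to the benzene ring. The closest known reaction is the Claisen (Dieckmann-type) cyclisation of 3,5,7-triketo esters and of their pyranone-masked forms to acylphloroglucinols with the same base, here with the 3-carbonyl held as the enol ether of the dihydrofuran. The six-membered ring closes in a 6-(enolexo)-exo-trig mode and no stereocentre is created. The step needs C- over O-acylation and reaction through C5, not C7: magnesium chelation favours the carbon nucleophile, O-acylation to a furopyranone is undone by methoxide whereas aromatisation makes C-acylation irreversible, and C7 could reach either carbonyl only through a four-membered ring. The diketone is the most acidic site, so the main anion is the reactive one and the ester stays a neutral electrophile. C2 is an allylic ether carbon without an acidic hydrogen, and the acyl α-centre is shielded because the adjacent diketone, and later the phenoxide-conjugated aryl ketone, is already deprotonated.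

Step 9
Reactants: 13 pentan-3-one
Product: 14 trimethyl(pent-2-en-3-yloxy)silane (E/Z mixture)
Conditions: Me3SiCl (1.2 equiv), Et3N (2.4 equiv), DMF, 80 °C
Reagents that add atoms: chlorotrimethylsilane, C[Si](C)(C)Cl
Why: Silyl enol ether formation from a symmetrical ketone can give only one regioisomer, and the alkene geometry is irrelevant because this carbon ends up sp2 in the pyranone.

Step 10
Reactants: 14 trimethyl(pent-2-en-3-yloxy)silane
Product: 16 6-ethyl-4-hydroxy-5-methyl-2H-pyran-2-one, via diketoacyl chloride 15 (not isolated)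
Conditions: CH2(COCl)2 (1.0 equiv), Et2O, −78 °C → rt
Reagents that add atoms: malonyl dichloride, O=C(Cl)CC(=O)Cl
Why: C-Acylation of the silyl enol ether by one acid chloride group, followed by attack of the enol oxygen of 15 on the second, closes the 4-hydroxy-2-pyranone, a known annulation of silyl enol ethers with malonyl dichloride.

Step 11
Reactants: 12 (R)-1-[(R)-4,6-dihydroxy-2-(prop-1-en-2-yl)-2,3-dihydrobenzofuran-5-yl]-2-methylbutan-1-one
Product: 17 (R)-1-[(R)-7-[(dimethylamino)methyl]-4,6-dihydroxy-2-(prop-1-en-2-yl)-2,3-dihydrobenzofuran-5-yl]-2-methylbutan-1-one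
Conditions: CH2=NMe2+ I− (1.05 equiv), CH2Cl2, rt; aq. NaHCO3
Reagents that add atoms: dimethyl(methylidene)ammonium iodide, C=[N+](C)C.[I-]
Why: Mannich reaction of the preformed iminium salt at C7, the only unsubstituted ring carbon, under neutral anhydrous conditions that spare the isopropenyl group and both stereocentres and give a Mannich base that does not ionise at room temperature.

Step 12
Reactants: 17 (R)-1-[(R)-7-[(dimethylamino)methyl]-4,6-dihydroxy-2-(prop-1-en-2-yl)-2,3-dihydrobenzofuran-5-yl]-2-methylbutan-1-one; 16 6-ethyl-4-hydroxy-5-methyl-2H-pyran-2-one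
Product: 19 6-ethyl-4-hydroxy-3-({(2R)-4,6-dihydroxy-5-[(2R)-2-methylbutanoyl]-2-(prop-1-en-2-yl)-2,3-dihydro-1-benzofuran-7-yl}methyl)-5-methyl-2H-pyran-2-one, via ortho-quinone methide 18 (not isolated)
Conditions: 16 (1.2 equiv), 1,4-dioxane, 80 °C, N2 stream
Reagents that add atoms: none
Why: On heating with the acidic pyranone the Mannich base loses dimethylamine to give quinone methide 18, which C3 of the 4-hydroxy-2-pyranone captures in a Michael addition that restores the aromatic ring (the known alkylation of 1,3-dicarbonyl compounds by phenolic Mannich bases), and since neither partner has another free nucleophilic carbon only the mixed methylene-bridged product is expected.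

**Compound list**
1 | 3-methylbut-2-en-1-yl acetate (prenyl acetate) | CC(C)=CCOC(C)=O | starting material
2 | (E)-4-hydroxy-3-methylbut-2-en-1-yl acetate | CC(=O)OC/C=C(\C)CO | intermediate
3 | methyl acetoacetate | COC(=O)CC(C)=O | starting material
4 | methyl (E)-2-acetyl-6-hydroxy-5-methylhex-4-enoate (racemic at C2) | COC(=O)C(C(C)=O)C/C=C(\C)CO | intermediate
5 | methyl (E)-2-acetyl-6-[(methoxycarbonyl)oxy]-5-methylhex-4-enoate (racemic at C2) | COC(=O)C(C(C)=O)C/C=C(\C)COC(=O)OC | intermediate
6 | methyl (R)-2-methyl-5-(prop-1-en-2-yl)-4,5-dihydrofuran-3-carboxylate | C=C(C)[C@H]1CC(C(=O)OC)=C(C)O1 | intermediate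
7 | methyl (R)-2-(2-oxopropyl)-5-(prop-1-en-2-yl)-4,5-dihydrofuran-3-carboxylate | C=C(C)[C@H]1CC(C(=O)OC)=C(CC(C)=O)O1 | intermediate
8 | (R)-2-methylbutanoic acid | CC[C@@H](C)C(=O)O | starting material
9 | (R)-N-methoxy-N,2-dimethylbutanamide | CC[C@@H](C)C(=O)N(C)OC | intermediate
10 | methyl (R)-2-[(R)-5-methyl-2,4-dioxoheptyl]-5-(prop-1-en-2-yl)-4,5-dihydrofuran-3-carboxylate | C=C(C)[C@H]1CC(C(=O)OC)=C(CC(=O)CC(=O)[C@H](C)CC)O1 | intermediate
11 | (2R)-5-[(2R)-2-methylbutanoyl]-2-(prop-1-en-2-yl)-2,3,5,7-tetrahydro-1-benzofuran-4,6-dione (cyclic triketone, C5 undefined) | C=C(C)[C@H]1CC2=C(O1)CC(=O)C(C(=O)[C@H](C)CC)C2=O | intermediate (not isolated)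
12 | (R)-1-[(R)-4,6-dihydroxy-2-(prop-1-en-2-yl)-2,3-dihydrobenzofuran-5-yl]-2-methylbutan-1-one | C=C(C)[C@H]1Cc2c(O)c(C(=O)[C@H](C)CC)c(O)cc2O1 | intermediate
13 | pentan-3-one | CCC(=O)CC | starting material
14 | trimethyl(pent-2-en-3-yloxy)silane (E/Z mixture) | CC=C(CC)O[Si](C)(C)C | intermediate
15 | 4-methyl-3,5-dioxoheptanoyl chloride | CCC(=O)C(C)C(=O)CC(=O)Cl | intermediate (not isolated)
16 | 6-ethyl-4-hydroxy-5-methyl-2H-pyran-2-one | CCc1oc(=O)cc(O)c1C | intermediate
17 | (R)-1-[(R)-7-[(dimethylamino)methyl]-4,6-dihydroxy-2-(prop-1-en-2-yl)-2,3-dihydrobenzofuran-5-yl]-2-methylbutan-1-one | C=C(C)[C@H]1Cc2c(O)c(C(=O)[C@H](C)CC)c(O)c(CN(C)C)c2O1 | intermediate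
18 | (2R)-4-hydroxy-7-methylidene-5-[(2R)-2-methylbutanoyl]-2-(prop-1-en-2-yl)-2,3-dihydro-1-benzofuran-6(7H)-one (ortho-quinone methide) | C=C(C)[C@H]1CC2=C(O1)C(=C)C(=O)C(C(=O)[C@H](C)CC)=C2O | intermediate (not isolated)
19 | 6-ethyl-4-hydroxy-3-({(2R)-4,6-dihydroxy-5-[(2R)-2-methylbutanoyl]-2-(prop-1-en-2-yl)-2,3-dihydro-1-benzofuran-7-yl}methyl)-5-methyl-2H-pyran-2-one | C=C(C)[C@H]1Cc2c(O)c(C(=O)[C@H](C)CC)c(O)c(Cc3c(O)c(C)c(CC)oc3=O)c2O1 | target

**Step count and risks**
Total step count: 12. Longest linear sequence: 9 steps (1, 2, 3, 4, 5, 7, 8, 11, 12).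

Steps most likely to fail:

1. Step 8. Methoxide may cleave the diketone by a retro-Claisen reaction, or reversible O-acylation and partial enolisation towards C7 may keep C-acylation from taking over. The fallback closes the ring before the acyl group is present and adds the ketone afterwards. It sets out from 7, which is heated with NaOMe in MeOH so that its methyl ketone carbon closes onto the ester, giving (R)-2-(prop-1-en-2-yl)-2,3-dihydrobenzofuran-4,6-diol F1. MOMCl and i-Pr2NEt in CH2Cl2 convert it into (R)-4,6-bis(methoxymethoxy)-2-(prop-1-en-2-yl)-2,3-dihydrobenzofuran F2. Directed ortho-metalation with n-BuLi in THF at 0 °C lithiates C5 between the two acetal ethers, and quenching with amide 9 at −78 °C gives (R)-1-[(R)-4,6-bis(methoxymethoxy)-2-(prop-1-en-2-yl)-2,3-dihydrobenzofuran-5-yl]-2-methylbutan-1-one F3. ZnBr2 and n-PrSH in CH2Cl2 at 0 °C remove both acetals, and the route is rejoined at 12.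

2. Step 4. The ligand may discriminate poorly between the two allyl faces in the ring-closing attack, or reversible ionisation of the allylic enol ether may erode the selectivity. The fallback takes the stereocentre from a reagent-controlled epoxidation and an SN2 ring closure. It sets out from 4. Sharpless asymmetric epoxidation (Ti(OiPr)4, L-(+)-diethyl tartrate, t-BuOOH, 4 Å molecular sieves, CH2Cl2, −20 °C) should give methyl 2-acetyl-3-[(2S,3S)-3-(hydroxymethyl)-3-methyloxiran-2-yl]propanoate F4. With DBU in CH2Cl2 the enol oxygen opens the epoxide at the secondary carbon (5-exo-tet, inversion) to methyl (R)-5-[(S)-1,2-dihydroxypropan-2-yl]-2-methyl-4,5-dihydrofuran-3-carboxylate F5. 1,1'-Thiocarbonyldiimidazole in THF gives methyl (R)-2-methyl-5-[(S)-4-methyl-2-sulfanylidene-1,3-dioxolan-4-yl]-4,5-dihydrofuran-3-carboxylate F6, and Corey–Winter elimination in refluxing P(OMe)3 turns the diol carbons into the isopropenyl group, rejoining the route at 6.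

3. Step 7. Proton transfer between dianion and amide may compete with addition, the dianion may react through its internal carbon, or the α-methyl centre may partly epimerise in the strongly basic medium. The fallback replaces the acylation by an aldol addition and an oxidation. It sets out from 9, which is reduced with i-Bu2AlH in CH2Cl2 at −78 °C to (R)-2-methylbutanal F7, used at once as a cold solution. The dianion of 7 (LiN(iPr)2, 2.2 equiv, THF, −78 °C) adds to it through the terminal carbon to give methyl (R)-2-[(5R)-4-hydroxy-5-methyl-2-oxoheptyl]-5-(prop-1-en-2-yl)-4,5-dihydrofuran-3-carboxylate F8 as a mixture of carbinol epimers. Dess–Martin periodinane (1.1 equiv) in CH2Cl2 oxidises both epimers to the diketone, and the route is rejoined at 10.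

**Further compounds**
F1 | step 8 | (R)-2-(prop-1-en-2-yl)-2,3-dihydrobenzofuran-4,6-diol | C=C(C)[C@H]1Cc2c(O)cc(O)cc2O1
F2 | step 8 | (R)-4,6-bis(methoxymethoxy)-2-(prop-1-en-2-yl)-2,3-dihydrobenzofuran | C=C(C)[C@H]1Cc2c(OCOC)cc(OCOC)cc2O1
F3 | step 8 | (R)-1-[(R)-4,6-bis(methoxymethoxy)-2-(prop-1-en-2-yl)-2,3-dihydrobenzofuran-5-yl]-2-methylbutan-1-one | C=C(C)[C@H]1Cc2c(OCOC)c(C(=O)[C@H](C)CC)c(OCOC)cc2O1
F4 | step 4 | methyl 2-acetyl-3-[(2S,3S)-3-(hydroxymethyl)-3-methyloxiran-2-yl]propanoate | COC(=O)C(C(C)=O)C[C@@H]1O[C@@]1(C)CO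
F5 | step 4 | methyl (R)-5-[(S)-1,2-dihydroxypropan-2-yl]-2-methyl-4,5-dihydrofuran-3-carboxylate | OC[C@](C)(O)[C@H]1CC(C(=O)OC)=C(C)O1
F6 | step 4 | methyl (R)-2-methyl-5-[(S)-4-methyl-2-sulfanylidene-1,3-dioxolan-4-yl]-4,5-dihydrofuran-3-carboxylate | S=C1OC[C@](C)(O1)[C@H]2CC(C(=O)OC)=C(C)O2
F7 | step 7 | (R)-2-methylbutanal | CC[C@@H](C)C=O
F8 | step 7 | methyl (R)-2-[(5R)-4-hydroxy-5-methyl-2-oxoheptyl]-5-(prop-1-en-2-yl)-4,5-dihydrofuran-3-carboxylate | C=C(C)[C@H]1CC(C(=O)OC)=C(CC(=O)CC(O)[C@H](C)CC)O1
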